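**Plan**

1. Numbering used (daucane): C1 = quaternary ring-fusion carbon (CH3), C2–C3 = CH2CH2, C4 = C(OH)(i-Pr), C5 = ring-fusion CH, C6 = CH–O-anisoyl, C7=C8(CH3), C9 = CHOH, C10 = CH2.
2. Cuts: the anisoate C–O bond; C7=C8 (metathesis, opens the seven-membered ring); C4–i-Pr (leaves a cyclopentanone); C3–C4 and C1–C5 together (opens the five-membered ring to an acyclic allyl vinyl ether); the enol ether C4–O bond (two fragments).
3. Enabling feature: in the five-membered ring the quaternary C1 is vicinal to the tertiary C5, C4 is the oxygenated carbon next to C5, and C2–C3 is an unfunctionalised ethylene bridge. This is a 2,3,3-trisubstituted cyclopentanone, the hydroacylation product of the 4-pentenal that a Claisen rearrangement delivers; C4 is therefore carried at the aldehyde/ketone level through the key step.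
4. Forward: allylic alcohol (C1–C3, C8–C10) + vinyl iodide (C4–C7) → allyl vinyl ether → cyclopentanone (five-membered ring first) → i-Pr addition → seven-membered ring by metathesis → anisoate.
5. Stereochemistry: C9 and C6 from catalytic enantioselective additions to methacrolein and crotonaldehyde; C1 and C5 from the chair Claisen step (E,E geometry, face set by C6); C4 from addition anti to the C5 side chain.

Key step: step 9

Remark: (R)-TRIP and (R,R)-ProPhenol are the catalyst antipodes expected, by analogy with aryl aldehydes and enals, to give the (R)-carbinol 3 and the (S)-carbinol 10; if either sense proves opposite, the mirror-image catalyst is taken with no other change.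

**Route**

Step 1
Reactants: 1 methacrolein; 2 allenylboronic acid pinacol ester
Product: 3 (3R)-2-methylhex-1-en-5-yn-3-ol
Conditions: (R)-TRIP (5 mol %), 4 Å MS, PhMe, −30 °C; aq. work-up
Reagents that add atoms: none
Why: Chiral phosphoric acid-catalysed propargylboration ((R)-TRIP = (R)-3,3'-bis(2,4,6-triisopropylphenyl)-BINOL hydrogen phosphate): the allenylboronate adds through a closed six-membered SE2' transition state in which the phosphate shields one aldehyde face, which should set the C9 carbinol centre as R and give the homopropargylic alcohol.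

Step 2
Reactants: 3 (3R)-2-methylhex-1-en-5-yn-3-ol
Product: 4 tert-butyldimethyl{[(3R)-2-methylhex-1-en-5-yn-3-yl]oxy}silane
Conditions: TBSCl, imidazole, DMF, 0 °C to rt
Reagents that add atoms: tert-butyldimethylsilyl chloride CC(C)(C)[Si](C)(C)Cl
Why: Routine silyl ether formation at the secondary hydroxyl; the stereocentre is untouched and the ether should survive AlMe3, base, heat, organometallic addition and metathesis.

Step 3
Reactants: 4 tert-butyldimethyl{[(3R)-2-methylhex-1-en-5-yn-3-yl]oxy}silane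
Product: 6 (2E,5R)-5-[(tert-butyldimethylsilyl)oxy]-3,6-dimethylhepta-2,6-dien-1-ol, via alkenyldimethylalane 5 (not isolated)
Conditions: AlMe3 (2.5 equiv), Cp2ZrCl2 (0.25 equiv), CH2Cl2, 0 °C to rt; then (CH2O)n, THF, 0 °C to rt; aq. work-up
Reagents that add atoms: trimethylaluminium C[Al](C)C; paraformaldehyde (formaldehyde unit) C=O
Why: Negishi zirconium-catalysed carboalumination adds CH3 and Al syn across the terminal alkyne with aluminium on the terminal carbon (the 1,1-disubstituted alkene is inert), and the alkenylalane is hydroxymethylated with retention, which should fix the E trisubstituted olefin that later holds the C10 chain equatorial in the Claisen chair.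

Step 4
Reactants: 7 (E)-crotonaldehyde; 8 ethynyltrimethylsilane
Product: 10 (3S,4E)-1-(trimethylsilyl)hex-4-en-1-yn-3-ol, via alkynyl(methyl)zinc 9 (not isolated)
Conditions: Me2Zn (3 equiv), (R,R)-ProPhenol (20 mol %), Ph3PO (40 mol %), PhMe, 0 °C; aq. work-up
Reagents that add atoms: none
Why: Trost's zinc–ProPhenol alkynylation: the alkynylzinc formed in situ adds 1,2 to the enal inside the dinuclear zinc complex, whose chiral pocket should select the aldehyde face that gives the S carbinol (the later C6).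

Step 5
Reactants: 10 (3S,4E)-1-(trimethylsilyl)hex-4-en-1-yn-3-ol
Product: 11 (3S,4E)-hex-4-en-1-yn-3-ol
Conditions: K2CO3 (cat.), MeOH, rt
Reagents that add atoms: none
Why: Methanolysis of the alkynyl C–Si bond under mild base (protiodesilylation) leaves the bis-unsaturated carbinol and its configuration intact.

Step 6
Reactants: 11 (3S,4E)-hex-4-en-1-yn-3-ol
Product: 12 1-({[(3S,4E)-hex-4-en-1-yn-3-yl]oxy}methyl)-4-methoxybenzene
Conditions: NaH (1.05 equiv), 4-methoxybenzyl chloride, Bu4NI (cat.), THF/DMF, 0 °C to rt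
Reagents that add atoms: 4-methoxybenzyl chloride COc1ccc(CCl)cc1
Why: Williamson etherification of the sodium alkoxide (the hydroxyl is far more acidic than the alkyne C–H) installs an ether that tolerates the later organometallic and thermal steps, serves as the inside alkoxy group in step 9 and is cleaved oxidatively in step 12; the C–O bond at the stereocentre is not broken.

Step 7
Reactants: 12 1-({[(3S,4E)-hex-4-en-1-yn-3-yl]oxy}methyl)-4-methoxybenzene
Product: 14 1-({[(1E,3S,4E)-1-iodohexa-1,4-dien-3-yl]oxy}methyl)-4-methoxybenzene, via alkenylzirconocene chloride 13 (not isolated)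
Conditions: Cp2Zr(H)Cl (1.3 equiv), THF, rt, dark; then iodine, 0 °C
Reagents that add atoms: iodine [I][I]
Why: Hydrozirconation adds Zr–H syn to the terminal alkyne much faster than to the internal alkene, with zirconium on the terminal carbon, and iodinolysis of the C–Zr bond proceeds with retention, which should give the E vinyl iodide only.

Step 8
Reactants: 6 (2E,5R)-5-[(tert-butyldimethylsilyl)oxy]-3,6-dimethylhepta-2,6-dien-1-ol; 14 1-({[(1E,3S,4E)-1-iodohexa-1,4-dien-3-yl]oxy}methyl)-4-methoxybenzene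
Product: 15 tert-butyl{[(3R,5E)-7-({(1E,3S,4E)-3-[(4-methoxyphenyl)methoxy]hexa-1,4-dien-1-yl}oxy)-2,5-dimethylhepta-1,5-dien-3-yl]oxy}dimethylsilane
Conditions: CuI (10 mol %), 3,4,7,8-tetramethyl-1,10-phenanthroline (20 mol %), Cs2CO3 (1.5 equiv), PhMe, 80 °C
Reagents that add atoms: none
Why: Copper-catalysed Ullmann-type C–O coupling of a vinyl iodide with a primary allylic alcohol retains both double-bond geometries and is run below the temperature at which this hindered ether rearranges, so the E,E allyl vinyl ether needed for the chair transition state should be isolable (base-washed silica).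

Step 9
Reactants: 15 tert-butyl{[(3R,5E)-7-({(1E,3S,4E)-3-[(4-methoxyphenyl)methoxy]hexa-1,4-dien-1-yl}oxy)-2,5-dimethylhepta-1,5-dien-3-yl]oxy}dimethylsilane
Product: 17 (2S,3R)-3-{(2R)-2-[(tert-butyldimethylsilyl)oxy]-3-methylbut-3-en-1-yl}-2-{(1S,2E)-1-[(4-methoxyphenyl)methoxy]but-2-en-1-yl}-3-methylcyclopentan-1-one, via pent-4-enal 16 (not isolated)
Conditions: [RhCl(cod)]2 (5 mol %), dppe (10 mol %), PhCN, 130 °C, sealed tube
Reagents that add atoms: none
Why: Heating triggers a concerted suprafacial [3,3]-sigmatropic (Claisen) shift of the allyl vinyl ether through a chair transition state, which forms the C1–C5 bond and releases the C4 aldehyde as a 4-pentenal; the monovalent rhodium catalyst then adds into the aldehyde C–H bond, hydrometalates the new vinyl group in the anti-Markovnikov sense and forms the C3–C4 bond by reductive elimination. The closest known reaction type is the rhodium-catalysed tandem Claisen rearrangement–hydroacylation of allyl vinyl ethers to 3,3-disubstituted cyclopentanones. Only the cyclopentanone ring closes here, by C–C reductive elimination from a six-membered acylrhodacycle, which amounts to a 5-endo-trig addition of the acyl C–H bond across the vinyl group that the metal pathway makes possible. The quaternary C1 and the tertiary C5 are set together in the chair, in which the E enol ether and the E trisubstituted allyl unit hold the C6 and C10 chains equatorial and so put the C1 methyl group cis to the C5 side chain; which face of the enol ether reacts is controlled by the C6 stereocentre, with its 4-methoxybenzyloxy group inside and the propenyl group anti to the forming bond. The step needs this π-facial selectivity and chemoselectivity among three olefins in the hydroacylation; the latter is secured because only the vinyl group on the quaternary carbon is a terminal alkene held as a 4-pentenal (helped by the gem-dialkyl effect), while the propenyl group is internal and the isopropenyl group is too remote.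

Step 10
Reactants: 17 (2S,3R)-3-{(2R)-2-[(tert-butyldimethylsilyl)oxy]-3-methylbut-3-en-1-yl}-2-{(1S,2E)-1-[(4-methoxyphenyl)methoxy]but-2-en-1-yl}-3-methylcyclopentan-1-one
Product: 18 (1R,2S,3R)-3-{(2R)-2-[(tert-butyldimethylsilyl)oxy]-3-methylbut-3-en-1-yl}-2-{(1S,2E)-1-[(4-methoxyphenyl)methoxy]but-2-en-1-yl}-3-methyl-1-(propan-2-yl)cyclopentan-1-ol
Conditions: LaCl3·2LiCl (1.1 equiv), i-PrMgCl (1.5 equiv), THF, 0 °C; aq. work-up
Reagents that add atoms: isopropylmagnesium chloride CC(C)[Mg]Cl
Why: 1,2-Addition of the isopropyl Grignard reagent activated by the Lewis acidic, weakly basic lanthanum salt should suppress enolisation and β-hydride reduction of the hindered ketone, and the nucleophile should enter trans to the large C5 side chain, which places the new hydroxyl cis to that chain and to the C1 methyl group as in the target.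

Step 11
Reactants: 18 (1R,2S,3R)-3-{(2R)-2-[(tert-butyldimethylsilyl)oxy]-3-methylbut-3-en-1-yl}-2-{(1S,2E)-1-[(4-methoxyphenyl)methoxy]but-2-en-1-yl}-3-methyl-1-(propan-2-yl)cyclopentan-1-ol
Product: 19 (3R,3aS,4S,7R,8aR)-7-[(tert-butyldimethylsilyl)oxy]-4-[(4-methoxyphenyl)methoxy]-6,8a-dimethyl-3-(propan-2-yl)-1,2,3,3a,4,7,8,8a-octahydroazulen-3-ol
Conditions: second-generation Grubbs catalyst (10 mol %), PhMe (0.005 M), 80 °C
Reagents that add atoms: none
Why: Ring-closing olefin metathesis: ruthenium loads on the propenyl group and closes onto the isopropenyl group with loss of propene, which should give the seven-membered ring with the trisubstituted, necessarily Z, C7=C8 bond; the trans relation of the two side chains on the cyclopentane gives the trans ring fusion.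

Step 12
Reactants: 19 (3R,3aS,4S,7R,8aR)-7-[(tert-butyldimethylsilyl)oxy]-4-[(4-methoxyphenyl)methoxy]-6,8a-dimethyl-3-(propan-2-yl)-1,2,3,3a,4,7,8,8a-octahydroazulen-3-ol
Product: 20 (3R,3aS,4S,7R,8aR)-7-[(tert-butyldimethylsilyl)oxy]-6,8a-dimethyl-3-(propan-2-yl)-1,2,3,3a,4,7,8,8a-octahydroazulene-3,4-diol
Conditions: DDQ (1.3 equiv), CH2Cl2/pH 7 buffer, 0 °C
Reagents that add atoms: none
Why: Oxidative cleavage of the electron-rich 4-methoxybenzyl ether (hydride abstraction by DDQ, hydrolysis of the oxocarbenium ion) should free the C6 hydroxyl while the silyl ether, the tertiary alcohol and the ring olefin are left alone.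

Step 13
Reactants: 20 (3R,3aS,4S,7R,8aR)-7-[(tert-butyldimethylsilyl)oxy]-6,8a-dimethyl-3-(propan-2-yl)-1,2,3,3a,4,7,8,8a-octahydroazulene-3,4-diol; 21 4-methoxybenzoyl chloride
Product: 22 (3R,3aS,4S,7R,8aR)-7-[(tert-butyldimethylsilyl)oxy]-3-hydroxy-6,8a-dimethyl-3-(propan-2-yl)-1,2,3,3a,4,7,8,8a-octahydroazulen-4-yl 4-methoxybenzoate
Conditions: Et3N, DMAP (cat.), CH2Cl2, rt to 40 °C
Reagents that add atoms: none
Why: DMAP-catalysed acylation should take place only at the secondary C6 hydroxyl because the C4 hydroxyl is tertiary and flanked by the isopropyl group; the configuration at C6 is retained because its C–O bond is not broken.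

Step 14
Reactants: 22 (3R,3aS,4S,7R,8aR)-7-[(tert-butyldimethylsilyl)oxy]-3-hydroxy-6,8a-dimethyl-3-(propan-2-yl)-1,2,3,3a,4,7,8,8a-octahydroazulen-4-yl 4-methoxybenzoate
Product: 23 (3R,3aS,4S,7R,8aR)-3,7-dihydroxy-6,8a-dimethyl-3-(propan-2-yl)-1,2,3,3a,4,7,8,8a-octahydroazulen-4-yl 4-methoxybenzoate
Conditions: HF·pyridine, THF/pyridine, 0 °C to rt
Reagents that add atoms: none
Why: Fluoride-mediated cleavage of the Si–O bond under mildly acidic conditions should free the C9 hydroxyl without ester hydrolysis, acyl migration or allylic transposition.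

**Compound list**

1 | methacrolein (2-methylprop-2-enal) | CC(=C)C=O | starting material
2 | allenylboronic acid pinacol ester (4,4,5,5-tetramethyl-2-(propa-1,2-dien-1-yl)-1,3,2-dioxaborolane) | C=C=CB1OC(C)(C)C(C)(C)O1 | starting material
3 | (3R)-2-methylhex-1-en-5-yn-3-ol | C=C(C)[C@H](O)CC#C | intermediate
4 | tert-butyldimethyl{[(3R)-2-methylhex-1-en-5-yn-3-yl]oxy}silane | C=C(C)[C@H](O[Si](C)(C)C(C)(C)C)CC#C | intermediate
5 | {(1E,4R)-4-[(tert-butyldimethylsilyl)oxy]-2,5-dimethylhexa-1,5-dien-1-yl}dimethylalumane | C[Al](C)/C=C(\C)C[C@@H](O[Si](C)(C)C(C)(C)C)C(C)=C | intermediate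
6 | (2E,5R)-5-[(tert-butyldimethylsilyl)oxy]-3,6-dimethylhepta-2,6-dien-1-ol | OC/C=C(\C)C[C@@H](O[Si](C)(C)C(C)(C)C)C(C)=C | intermediate
7 | (E)-crotonaldehyde ((2E)-but-2-enal) | C/C=C/C=O | starting material
8 | ethynyltrimethylsilane | C#C[Si](C)(C)C | starting material
9 | methyl[(trimethylsilyl)ethynyl]zinc | C[Zn]C#C[Si](C)(C)C | intermediate
10 | (3S,4E)-1-(trimethylsilyl)hex-4-en-1-yn-3-ol | O[C@H](C#C[Si](C)(C)C)/C=C/C | intermediate
11 | (3S,4E)-hex-4-en-1-yn-3-ol | O[C@H](C#C)/C=C/C | intermediate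
12 | 1-({[(3S,4E)-hex-4-en-1-yn-3-yl]oxy}methyl)-4-methoxybenzene | COc1ccc(CO[C@H](C#C)/C=C/C)cc1 | intermediate
13 | chlorobis(cyclopentadienyl){(1E,3S,4E)-3-[(4-methoxyphenyl)methoxy]hexa-1,4-dien-1-yl}zirconium | COc1ccc(CO[C@H](/C=C/[Zr](Cl)(C2C=CC=C2)C2C=CC=C2)/C=C/C)cc1 | intermediate
14 | 1-({[(1E,3S,4E)-1-iodohexa-1,4-dien-3-yl]oxy}methyl)-4-methoxybenzene | COc1ccc(CO[C@H](/C=C/I)/C=C/C)cc1 | intermediate
15 | tert-butyl{[(3R,5E)-7-({(1E,3S,4E)-3-[(4-methoxyphenyl)methoxy]hexa-1,4-dien-1-yl}oxy)-2,5-dimethylhepta-1,5-dien-3-yl]oxy}dimethylsilane | COc1ccc(CO[C@H](/C=C/OC/C=C(\C)C[C@@H](O[Si](C)(C)C(C)(C)C)C(C)=C)/C=C/C)cc1 | intermediate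
16 | (2S,3S)-3-{(2R)-2-[(tert-butyldimethylsilyl)oxy]-3-methylbut-3-en-1-yl}-2-{(1S,2E)-1-[(4-methoxyphenyl)methoxy]but-2-en-1-yl}-3-methylpent-4-enal | O=C[C@H]([C@@H](OCc1ccc(OC)cc1)/C=C/C)[C@](C)(C=C)C[C@@H](O[Si](C)(C)C(C)(C)C)C(C)=C | intermediate
17 | (2S,3R)-3-{(2R)-2-[(tert-butyldimethylsilyl)oxy]-3-methylbut-3-en-1-yl}-2-{(1S,2E)-1-[(4-methoxyphenyl)methoxy]but-2-en-1-yl}-3-methylcyclopentan-1-one | O=C1CC[C@](C)(C[C@@H](O[Si](C)(C)C(C)(C)C)C(C)=C)[C@H]1[C@@H](OCc1ccc(OC)cc1)/C=C/C | intermediate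
18 | (1R,2S,3R)-3-{(2R)-2-[(tert-butyldimethylsilyl)oxy]-3-methylbut-3-en-1-yl}-2-{(1S,2E)-1-[(4-methoxyphenyl)methoxy]but-2-en-1-yl}-3-methyl-1-(propan-2-yl)cyclopentan-1-ol | CC(C)[C@]1(O)CC[C@](C)(C[C@@H](O[Si](C)(C)C(C)(C)C)C(C)=C)[C@H]1[C@@H](OCc1ccc(OC)cc1)/C=C/C | intermediate
19 | (3R,3aS,4S,7R,8aR)-7-[(tert-butyldimethylsilyl)oxy]-4-[(4-methoxyphenyl)methoxy]-6,8a-dimethyl-3-(propan-2-yl)-1,2,3,3a,4,7,8,8a-octahydroazulen-3-ol | COc1ccc(CO[C@H]2C=C(C)[C@H](O[Si](C)(C)C(C)(C)C)C[C@@]3(C)CC[C@@](O)(C(C)C)[C@H]23)cc1 | intermediate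
20 | (3R,3aS,4S,7R,8aR)-7-[(tert-butyldimethylsilyl)oxy]-6,8a-dimethyl-3-(propan-2-yl)-1,2,3,3a,4,7,8,8a-octahydroazulene-3,4-diol | O[C@H]1C=C(C)[C@H](O[Si](C)(C)C(C)(C)C)C[C@@]2(C)CC[C@@](O)(C(C)C)[C@H]12 | intermediate
21 | 4-methoxybenzoyl chloride | COc1ccc(C(Cl)=O)cc1 | starting material
22 | (3R,3aS,4S,7R,8aR)-7-[(tert-butyldimethylsilyl)oxy]-3-hydroxy-6,8a-dimethyl-3-(propan-2-yl)-1,2,3,3a,4,7,8,8a-octahydroazulen-4-yl 4-methoxybenzoate | COc1ccc(C(=O)O[C@H]2C=C(C)[C@H](O[Si](C)(C)C(C)(C)C)C[C@@]3(C)CC[C@@](O)(C(C)C)[C@H]23)cc1 | intermediate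
23 | (3R,3aS,4S,7R,8aR)-3,7-dihydroxy-6,8a-dimethyl-3-(propan-2-yl)-1,2,3,3a,4,7,8,8a-octahydroazulen-4-yl 4-methoxybenzoate | COc1ccc(C(=O)O[C@H]2C=C(C)[C@H](O)C[C@@]3(C)CC[C@@](O)(C(C)C)[C@H]23)cc1 | target

**Count and risks**

Total step count: 14. Longest linear sequence: 11 steps (steps 4 to 14).

Steps most likely to fail:

1. Step 9. The C6 ether may discriminate the two faces of the enol ether only weakly in the sigmatropic shift, and at 130 °C the acylrhodium may lose CO or a rhodium hydride may move the propenyl double bond. The fallback replaces 1,2-induction by a lithium chelate and makes the two bonds in separate steps; it sets out from 10 and 6 and comes back at 16. Alkynylsilane 10 is hydroborated at the silyl-bearing carbon with Cy2BH and oxidised with NaOH/H2O2 to (3R,4E)-3-hydroxyhex-4-enoic acid F1, which is esterified with 6 (EDC, DMAP, CH2Cl2) to (2E,5R)-5-[(tert-butyldimethylsilyl)oxy]-3,6-dimethylhepta-2,6-dien-1-yl (3R,4E)-3-hydroxyhex-4-enoate F2. Its dianion (LiN(i-Pr)2, 2.5 equiv, THF, −78 °C to rt) should undergo the ester enolate Claisen rearrangement inside a six-membered lithium chelate, the allyl unit entering anti to the propenyl group as in Fráter–Seebach alkylations, to give (2S,3S)-3-{(2R)-2-[(tert-butyldimethylsilyl)oxy]-3-methylbut-3-en-1-yl}-2-[(1S,2E)-1-hydroxybut-2-en-1-yl]-3-methylpent-4-enoic acid F3. Double 4-methoxybenzylation with 4-methoxybenzyl trichloroacetimidate (La(OTf)3 cat.) should give 4-methoxybenzyl (2S,3S)-3-{(2R)-2-[(tert-butyldimethylsilyl)oxy]-3-methylbut-3-en-1-yl}-2-{(1S,2E)-1-[(4-methoxyphenyl)methoxy]but-2-en-1-yl}-3-methylpent-4-enoate F4, and i-Bu2AlH at −78 °C should reduce the ester to aldehyde 16. This is then closed to 17 by hydroacylation alone ([Rh(dppe)]ClO4, CH2Cl2, rt).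

2. Step 10. Enolisation of the hindered ketone or β-elimination of the 4-methoxybenzyl ether may outrun addition, and the flexible monocycle may give poor facial selectivity. The fallback closes the seven-membered ring first; it sets out from 17 and comes back at 19. Ring-closing metathesis of 17 (second-generation Grubbs catalyst, PhMe, 80 °C) should give (3aS,4S,7R,8aR)-7-[(tert-butyldimethylsilyl)oxy]-4-[(4-methoxyphenyl)methoxy]-6,8a-dimethyl-2,3a,4,7,8,8a-hexahydroazulen-3(1H)-one F5. On this rigid trans-fused ketone i-PrLi/CeCl3 (THF, −78 °C) should add from the face opposite the angular methyl group and give 19 directly.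

3. Step 11. Ring closure may be slow because both reacting alkenes are flanked by protected allylic oxygens and one of them is 1,1-disubstituted, so that oligomerisation or olefin migration competes. The fallback uses a free allylic hydroxyl to assist the closure; it sets out from 18 and comes back at 19. Bu4NF (THF, rt) should remove the silyl group to give (1R,2S,3R)-3-[(2R)-2-hydroxy-3-methylbut-3-en-1-yl]-2-{(1S,2E)-1-[(4-methoxyphenyl)methoxy]but-2-en-1-yl}-3-methyl-1-(propan-2-yl)cyclopentan-1-ol F6, whose C9 hydroxyl should speed up ruthenium loading at the isopropenyl group. Metathesis (second-generation Grubbs catalyst, CH2Cl2, 40 °C) should then give (3R,3aS,4S,7R,8aR)-4-[(4-methoxyphenyl)methoxy]-6,8a-dimethyl-3-(propan-2-yl)-1,2,3,3a,4,7,8,8a-octahydroazulene-3,7-diol F7, and selective silylation of the secondary allylic hydroxyl (TBSCl, imidazole, DMF) returns 19.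

**Further compounds**

F1 | step 9 | (3R,4E)-3-hydroxyhex-4-enoic acid | O[C@H](CC(=O)O)/C=C/C
F2 | step 9 | (2E,5R)-5-[(tert-butyldimethylsilyl)oxy]-3,6-dimethylhepta-2,6-dien-1-yl (3R,4E)-3-hydroxyhex-4-enoate | O[C@H](CC(=O)OC/C=C(\C)C[C@@H](O[Si](C)(C)C(C)(C)C)C(C)=C)/C=C/C
F3 | step 9 | (2S,3S)-3-{(2R)-2-[(tert-butyldimethylsilyl)oxy]-3-methylbut-3-en-1-yl}-2-[(1S,2E)-1-hydroxybut-2-en-1-yl]-3-methylpent-4-enoic acid | OC(=O)[C@H]([C@@H](O)/C=C/C)[C@](C)(C=C)C[C@@H](O[Si](C)(C)C(C)(C)C)C(C)=C
F4 | step 9 | 4-methoxybenzyl (2S,3S)-3-{(2R)-2-[(tert-butyldimethylsilyl)oxy]-3-methylbut-3-en-1-yl}-2-{(1S,2E)-1-[(4-methoxyphenyl)methoxy]but-2-en-1-yl}-3-methylpent-4-enoate | COc1ccc(COC(=O)[C@H]([C@@H](OCc2ccc(OC)cc2)/C=C/C)[C@](C)(C=C)C[C@@H](O[Si](C)(C)C(C)(C)C)C(C)=C)cc1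
F5 | step 10 | (3aS,4S,7R,8aR)-7-[(tert-butyldimethylsilyl)oxy]-4-[(4-methoxyphenyl)methoxy]-6,8a-dimethyl-2,3a,4,7,8,8a-hexahydroazulen-3(1H)-one | COc1ccc(CO[C@H]2C=C(C)[C@H](O[Si](C)(C)C(C)(C)C)C[C@@]3(C)CCC(=O)[C@H]23)cc1
F6 | step 11 | (1R,2S,3R)-3-[(2R)-2-hydroxy-3-methylbut-3-en-1-yl]-2-{(1S,2E)-1-[(4-methoxyphenyl)methoxy]but-2-en-1-yl}-3-methyl-1-(propan-2-yl)cyclopentan-1-ol | CC(C)[C@]1(O)CC[C@](C)(C[C@@H](O)C(C)=C)[C@H]1[C@@H](OCc1ccc(OC)cc1)/C=C/C
F7 | step 11 | (3R,3aS,4S,7R,8aR)-4-[(4-methoxyphenyl)methoxy]-6,8a-dimethyl-3-(propan-2-yl)-1,2,3,3a,4,7,8,8a-octahydroazulene-3,7-diol | COc1ccc(CO[C@H]2C=C(C)[C@H](O)C[C@@]3(C)CC[C@@](O)(C(C)C)[C@H]23)cc1
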